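## Retrosynthetic overview

1. Longipinane numbering is used. C1 is the ketone carbon and C2=C3 the enone alkene. The four-membered ring is C4–C5–C11–C10 (C4 on C3, C11 on C1, C5 on C6, methyl-bearing C10 on C9). C6 is CMe2, C7 the senecioate carbinol, C8 a CH2, C9 the isovalerate carbinol.
2. Feature used: cutting only C5–C6, C5–C11 and C4–C10 opens the cyclobutane, both six-membered rings through C1–C2–C3 and the seven-membered ring C5–C6–C7–C8–C9–C10–C11. What remains is one regular triisoprenoid chain, C5–C4–C3–C2–C1–C11–C10–C9–C8–C7–C6, which is farnesyl.
3. Late stage: C7 ester by acylation. O9 ester and C7 carbinol together by an Evans–Tishchenko reaction on a 9-hydroxy-7-ketone. C9–O by conjugate borylation of a C8=C9 enone. C7=O from a single enzymatic C–H hydroxylation. C1=O by allylic oxidation of α-longipinene.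
4. Skeleton: α-longipinene from farnesyl diphosphate with a sesquiterpene synthase. Ring order: eleven-membered ring (C5–C6), then seven- plus six-membered rings (C5–C11), then cyclobutane plus the second six-membered ring (C4–C10).
5. Farnesyl diphosphate comes from farnesol through the allylic chloride.

Key step: step 3

Assumption: the synthase is a conifer humulene/longifolene-type enzyme re-tuned by active-site mutations toward α-longipinene. It is taken to give the (1R,2S,7R,8R) antipode, to be confirmed by chiral GC before scale-up.

Remark: farnesyl diphosphate is drawn as the free acid but is made, stored and used as its tris-ammonium salt. The C7 alcohol of step 5 is drawn as 7R, although either epimer serves because step 6 erases that centre. All verbenone-type enones are kept away from UV light.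

## Route

Step 1
Reactants: 1 (2E,6E)-farnesol
Product: 2 (2E,6E)-farnesyl chloride
Conditions: NCS, Me2S, CH2Cl2, −40 to 0 °C
Reagents that add atoms: N-chlorosuccinimide, O=C1CCC(=O)N1Cl
Why: Corey–Kim-type chlorination, in which the sulfonium-activated primary allylic oxygen is displaced by chloride in an SN2 sense under cold, neutral conditions, so neither allylic transposition nor loss of the 2E geometry is expected.

Step 2
Reactants: 2 (2E,6E)-farnesyl chloride
Product: 3 (2E,6E)-farnesyl diphosphate
Conditions: (n-Bu4N)3HP2O7, MeCN, 25 °C; then Dowex 50W-X8 (NH4+ form), aq. NH4HCO3; cellulose chromatography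
Reagents that add atoms: tris(tetrabutylammonium) hydrogen diphosphate, CCCC[N+](CCCC)(CCCC)CCCC.CCCC[N+](CCCC)(CCCC)CCCC.CCCC[N+](CCCC)(CCCC)CCCC.OP(=O)([O-])OP(=O)([O-])[O-]
Why: SN2 displacement of a primary allylic chloride by the acetonitrile-soluble diphosphate anion is the standard synthesis of allylic diphosphates, and cation exchange gives the water-soluble ammonium form that the enzyme accepts.

Step 3
Reactants: 3 (2E,6E)-farnesyl diphosphate
Product: 9 (1R,2S,7R,8R)-α-longipinene, via nerolidyl diphosphate 4 (not isolated), via humulyl cation 5 (not isolated), via allylic humulyl cation 6 (not isolated), via cis-himachalyl cation 7 (not isolated), via longipinyl cation 8 (not isolated)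
Conditions: recombinant α-longipinene synthase (purified), MgCl2, HEPES pH 7.5, DTT, 10% glycerol, pentane overlay, 30 °C; AgNO3–SiO2 chromatography
Reagents that add atoms: none
Why: The Mg2+ cluster pulls diphosphate off C5 of 3, returns it to C3 (4) so that the C3–C4 bond can rotate, and ionises again to a Z-allyl cation, whereupon C6 of the terminal alkene bonds to C5 (5), a 1,3-hydride shift from C5 to C7 gives allyl cation 6, C11 of the C10=C11 alkene bonds to C5 (7), C4 of the C3=C4 alkene bonds to the C10 cation (8) and a C2 proton is removed to give 9. The closest known reaction type is this very one, the ionisation-triggered cationic polyene cyclisation of farnesyl diphosphate by sesquiterpene synthases of the humulene–longifolene family, among whose established products α-longipinene is found. The eleven-membered ring closes 11-endo (anti-Markovnikov, the C7 cation lying inside the ring), the transannular C5–C11 bond splits it into the seven-membered ring (7-endo with respect to C10=C11) and a cyclohexene (6-exo), and the C4–C10 bond closes the cyclobutane 4-exo while completing the ring C1–C2–C3–C4–C10–C11 (6-endo). C5 and C11 arise together and are fixed by the faces of the allyl cation and the E-alkene that the folded chain presents in the pocket (cis-fused 7), whereas C10 and C4 arise in the last closure, where the tether lets the alkene reach only one face of the C10 cation, so the relative configuration of all four follows from ring geometry and the absolute sense from the chiral pocket alone. The step must prefer C4–C10 over C3–C10 bonding (the longifolene branch), C2 over methyl deprotonation (β-longipinene) and full cyclisation over early quenching (humulenes, himachalenes); nothing in the substrate secures this, only the pocket contour and the placement of the diphosphate base, which is why a variant tuned for 9 is used and minor hydrocarbons are removed on AgNO3–SiO2. The strain-raising cyclobutane closure is viable because 8 is tertiary, is held in the reactive fold and is deprotonated at once, which no simple acid in solution can imitate.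

Step 4
Reactants: 9 (1R,2S,7R,8R)-α-longipinene
Product: 10 (4R,5S,10R,11R)-longipin-2-en-1-one
Conditions: Rh2(cap)4 (cap = caprolactamate, cat.), t-BuOOH (70% aq.), K2CO3, CH2Cl2, 25 °C
Reagents that add atoms: tert-butyl hydroperoxide, CC(C)(C)OO
Why: This is a radical allylic oxidation of the α-pinene-to-verbenone type, in which the tert-butylperoxyl radical abstracts hydrogen from C1, the only allylic methylene (C4–H is a poorly overlapping cyclobutane bridgehead C–H and the C3 methyl is primary), and the mixed peroxide formed at C1 collapses to the enone without touching a stereocentre.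

Step 5
Reactants: 10 (4R,5S,10R,11R)-longipin-2-en-1-one
Product: 11 (7R)-7-hydroxylongipin-2-en-1-one
Conditions: evolved P450 BM3 variant (clarified lysate), NADP+ (cat.), glucose dehydrogenase, D-glucose, air, K2HPO4/KH2PO4 buffer pH 8.0, 2% EtOH, 25 °C
Reagents that add atoms: dioxygen, O=O
Why: Proposed new method: no enzyme is known to oxidise the seven-membered ring of a longipinane, so a P450 BM3 library has to be screened and evolved for C7; mechanistically the ferryl-oxo haem radical cation (tetravalent iron) abstracts a C7 hydrogen and returns OH by rebound, the C1 carbonyl having lowered the reactivity of C2=C3, the C3 methyl and the cyclobutane C–H bonds toward this electrophilic oxidant, so that only the C7, C8 and C9 methylenes compete and the pocket must decide among them; the closest known reaction type is the site-selective hydroxylation of unactivated CH2 groups in sesquiterpene lactones, sesquiterpene ketones and sclareolide by evolved P450 BM3 variants; only site selectivity is demanded, since the C7 configuration is erased in step 6.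

Step 6
Reactants: 11 (7R)-7-hydroxylongipin-2-en-1-one
Product: 12 longipin-2-ene-1,7-dione
Conditions: Dess–Martin periodinane, CH2Cl2, 25 °C
Reagents that add atoms: none
Why: Dess–Martin oxidation takes a hindered secondary alcohol to the ketone under neutral conditions that leave the enone and the cyclobutane alone, and both C7 epimers converge on 12.

Step 7
Reactants: 12 longipin-2-ene-1,7-dione
Product: 13 longipina-2,8-diene-1,7-dione
Conditions: IBX, DMSO–PhF, 70 °C
Reagents that add atoms: none
Why: IBX dehydrogenation passes through the only possible enol of the C7 ketone (C7=C8, C6 being quaternary) and must stop at the C8=C9 enone because C10 is quaternary, while the C1 enone offers only the non-enolisable bridgehead C11–H.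

Step 8
Reactants: 13 longipina-2,8-diene-1,7-dione
Product: 15 (9R)-9-hydroxylongipin-2-ene-1,7-dione, via C9 pinacol boronate 14 (not isolated)
Conditions: CuCl (cat.), NaOt-Bu (cat.), (R,R)-QuinoxP* (cat.; or its antipode, whichever a pilot pair of runs shows to deliver boron syn to C11), B2pin2, MeOH, THF, 25 °C; then NaBO3·4H2O, THF–H2O, 25 °C
Reagents that add atoms: bis(pinacolato)diboron (Bpin of 14), CC1(C)OB(OC1(C)C)B1OC(C)(C)C(C)(C)O1; sodium perborate (hydroxyl oxygen of 15), [Na+].[O-]OB=O
Why: In this copper-catalysed conjugate borylation with stereoretentive perborate oxidation, the copper boryl should add to the β-monosubstituted C8=C9 enone well before the β,β-disubstituted C2=C3 enone, and because the two faces of C9 are flanked by near-equivalent cyclobutane C–H groups (C4–H and C11–H) the 9R centre is set by the chiral bisphosphine (catalyst control) with little substrate mismatch.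

Step 9
Reactants: 15 (9R)-9-hydroxylongipin-2-ene-1,7-dione; 16 3-methylbutanal
Product: 18 (7R,9R)-7-hydroxy-1-oxolongipin-2-en-9-yl 3-methylbutanoate, via samarium hemiacetal 17 (not isolated)
Conditions: SmI2 (cat., premixed with excess 16 until decolourised), THF, −10 °C, dark
Reagents that add atoms: 3-methylbutanal 16, CC(C)CC=O
Why: In the Evans–Tishchenko reaction the C9 hydroxyl adds to 16, and the hemiacetal hydrogen of 17 passes through a samarium-chelated six-membered transition state to the C7 carbonyl face syn to O9, so the new C7–OH is trans to C9–O (7R) and the isovalerate is placed on O9 in the same event, which settles the order of acylation, while the trivalent samarium catalyst formed beforehand leaves the C1 enone untouched.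

Step 10
Reactants: 18 (7R,9R)-7-hydroxy-1-oxolongipin-2-en-9-yl 3-methylbutanoate; 19 3-methylbut-2-enoyl chloride
Product: 20 (7R,9R)-9-(3-methylbutanoyloxy)-1-oxolongipin-2-en-7-yl 3-methylbut-2-enoate (CNP0214473.1)
Conditions: DMAP, pyridine, CH2Cl2, 0 to 40 °C
Reagents that add atoms: 3-methylbut-2-enoyl chloride 19, CC(C)=CC(Cl)=O
Why: DMAP-catalysed acylation esterifies the one remaining, neopentylic C7–OH without touching the C7–O bond (7R retained), the weak base pyridine keeps vinylketene formation and hence deconjugation of the senecioyl group low, and the trans-1,3 arrangement disfavours acyl migration from O9.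

## Compound list

1 | (2E,6E)-farnesol | CC(C)=CCC/C(C)=C/CC/C(C)=C/CO | starting material
2 | (2E,6E)-farnesyl chloride | CC(C)=CCC/C(C)=C/CC/C(C)=C/CCl | intermediate
3 | (2E,6E)-farnesyl diphosphate (used as tris-ammonium salt) | CC(C)=CCC/C(C)=C/CC/C(C)=C/COP(=O)(O)OP(=O)(O)O | intermediate
4 | (6E)-nerolidyl diphosphate, enzyme-bound; the tertiary centre is fixed by the enzyme and lost on re-ionisation | CC(C)=CCC/C(C)=C/CCC(C)(C=C)OP(=O)(O)OP(=O)(O)O | intermediate
5 | humulyl cation (eleven-membered ring, cation at C7, C3=C4 Z, C10=C11 E) | C1C/C(C)=C/CC/C(C)=C\CC(C)(C)[CH+]1 | intermediate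
6 | allylic humulyl cation (after the C5-to-C7 hydride shift; allyl cation C5–C4–C3) | C1C/C(C)=C/CC/C(C)=C\[CH+]C(C)(C)C1 | intermediate
7 | cis-himachalyl cation (cis-fused six/seven rings, cation at C10) | C1CC[C+](C)[C@@H]2CCC(C)=C[C@@H]2C1(C)C | intermediate
8 | longipinyl cation (tricycle, cation at C3) | C1CC[C@@]2(C)[C@@H]3CC[C+](C)[C@H]2[C@@H]3C1(C)C | intermediate
9 | α-longipinene, (1R,2S,7R,8R)-2,6,6,9-tetramethyltricyclo[5.4.0.0(2,8)]undec-9-ene | C1CC[C@@]2(C)[C@@H]3CC=C(C)[C@H]2[C@@H]3C1(C)C | intermediate
10 | (4R,5S,10R,11R)-longipin-2-en-1-one | C1CC[C@@]2(C)[C@@H]3C(=O)C=C(C)[C@H]2[C@@H]3C1(C)C | intermediate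
11 | (7R)-7-hydroxylongipin-2-en-1-one (ring centres as in 10) | O[C@@H]1CC[C@@]2(C)[C@@H]3C(=O)C=C(C)[C@H]2[C@@H]3C1(C)C | intermediate
12 | longipin-2-ene-1,7-dione (ring centres as in 10) | O=C1CC[C@@]2(C)[C@@H]3C(=O)C=C(C)[C@H]2[C@@H]3C1(C)C | intermediate
13 | longipina-2,8-diene-1,7-dione (ring centres as in 10) | O=C1C=C[C@@]2(C)[C@@H]3C(=O)C=C(C)[C@H]2[C@@H]3C1(C)C | intermediate
14 | (9R)-9-(pinacolatoboryl)longipin-2-ene-1,7-dione, boron syn to C11 | O=C1C[C@@H](B4OC(C)(C)C(C)(C)O4)[C@@]2(C)[C@@H]3C(=O)C=C(C)[C@H]2[C@@H]3C1(C)C | intermediate
15 | (9R)-9-hydroxylongipin-2-ene-1,7-dione, OH syn to C11 | O=C1C[C@@H](O)[C@@]2(C)[C@@H]3C(=O)C=C(C)[C@H]2[C@@H]3C1(C)C | intermediate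
16 | 3-methylbutanal | CC(C)CC=O | starting material
17 | O9 hemiacetal of 15 with 16 (samarium-bound; either configuration at the hemiacetal carbon) | O=C1C[C@@H](OC(O)CC(C)C)[C@@]2(C)[C@@H]3C(=O)C=C(C)[C@H]2[C@@H]3C1(C)C | intermediate
18 | (4R,5S,7R,9R,10R,11R)-7-hydroxy-1-oxolongipin-2-en-9-yl 3-methylbutanoate | O[C@@H]1C[C@@H](OC(=O)CC(C)C)[C@@]2(C)[C@@H]3C(=O)C=C(C)[C@H]2[C@@H]3C1(C)C | intermediate
19 | 3-methylbut-2-enoyl chloride | CC(C)=CC(Cl)=O | starting material
20 | (4R,5S,7R,9R,10R,11R)-9-(3-methylbutanoyloxy)-1-oxolongipin-2-en-7-yl 3-methylbut-2-enoate, CNP0214473.1 | CC(C)=CC(=O)O[C@@H]1C[C@@H](OC(=O)CC(C)C)[C@@]2(C)[C@@H]3C(=O)C=C(C)[C@H]2[C@@H]3C1(C)C | target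

## Step count and risks

Total step count: 10. Longest linear sequence: 10 steps (1 to 20); 16 and 19 are purchased.

**Step 5 (labelled step).**
- What may go wrong: hydrogen abstraction may keep favouring the exposed C8 methylene or the C3 methyl through every round of evolution. Turnover on this compact ketone may also stay uncoupled, so that cofactor is consumed without oxygen transfer.
- Fallback: this uses known chemistry, sets out from 10 and comes back at 13.
- First, 10 undergoes quinuclidine-mediated anodic C–H oxidation (quinuclidine, Me4NBF4, HFIP, MeCN, O2, carbon anode, nickel cathode). This is a polarity- and size-governed hydrogen-atom abstraction. It should pick the methylene farthest from both quaternary carbons and from the carbonyl, giving longipin-2-ene-1,8-dione F1. Any C7 ketone formed alongside is 12 and joins the main line.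
- Kinetic enolisation (LDA, THF, −78 °C) and trapping with N-(5-chloro-2-pyridyl)triflimide gives 1-oxolongipina-2,8-dien-8-yl triflate F2.
- Formate reduction (Pd(OAc)2, PPh3, HCO2H, n-Bu3N, DMF, 60 °C) through zerovalent palladium gives longipina-2,8-dien-1-one F3.
- Allylic oxidation with CrO3 and 3,5-dimethylpyrazole (CH2Cl2, −20 °C) gives 13.
- Enolisation toward C7 instead of C9 costs nothing in principle, because both alkenes are oxidised through the same C7–C8–C9 allyl system. Regiocontrol in the last oxidation is weak, however, and chromatographic separation of the enone regioisomers must be accepted.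

**Step 8.**
- What may go wrong: facial selectivity at C9 may be poor, because the substrate has no bias of its own and all control rests on the ligand. Addition next to the quaternary C10 may also be sluggish enough for borylation at C3 to compete.
- Fallback: this sets out from 13 and comes back at 15.
- Weitz–Scheffer epoxidation (t-BuOOH, DBU, CH2Cl2) forms the C9–O bond directly and should again favour the less substituted enone.
- The diastereomer with the oxirane oxygen syn to C11, (8S,9S)-8,9-epoxylongipin-2-ene-1,7-dione F4, is separated and assigned at this rigid stage (NOE to C11–H against C4–H).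
- F4 is then opened at the C8–O bond with Na[PhSeB(OEt)3] (from PhSeSePh and NaBH4, EtOH). This leaves the C9–O bond and its configuration intact and gives 15.

**Step 9.**
- What may go wrong: hydride transfer to the neopentylic C7 carbonyl may be slow. Retro-aldol opening at C8–C9, β-elimination back toward the enone, or self-Tishchenko consumption of the aldehyde could then take over.
- Fallback: this sets out from 15 and comes back at 18.
- Evans–Saksena reduction (Me4NBH(OAc)3, MeCN–AcOH, −20 °C) delivers hydride from boron bound to O9. It reduces only the hydroxyl-flanked C7 ketone and gives the trans-diol (7R,9R)-7,9-dihydroxylongipin-2-en-1-one F5.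
- One equivalent of 3-methylbutanoyl chloride (pyridine, CH2Cl2, −20 °C) should then acylate C9–OH, which sits next to the tied-back cyclobutane carbon C10, before C7–OH, which sits next to the gem-dimethyl carbon C6. This gives 18.

## Further compounds

F1 | step 5 | longipin-2-ene-1,8-dione (ring centres as in 10) | C1C(=O)C[C@@]2(C)[C@@H]3C(=O)C=C(C)[C@H]2[C@@H]3C1(C)C
F2 | step 5 | 1-oxolongipina-2,8-dien-8-yl trifluoromethanesulfonate | C1C(OS(=O)(=O)C(F)(F)F)=C[C@@]2(C)[C@@H]3C(=O)C=C(C)[C@H]2[C@@H]3C1(C)C
F3 | step 5 | longipina-2,8-dien-1-one | C1C=C[C@@]2(C)[C@@H]3C(=O)C=C(C)[C@H]2[C@@H]3C1(C)C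
F4 | step 8 | (8S,9S)-8,9-epoxylongipin-2-ene-1,7-dione, oxirane oxygen syn to C11 | O=C1[C@H]4O[C@H]4[C@@]2(C)[C@@H]3C(=O)C=C(C)[C@H]2[C@@H]3C1(C)C
F5 | step 9 | (7R,9R)-7,9-dihydroxylongipin-2-en-1-one | O[C@@H]1C[C@@H](O)[C@@]2(C)[C@@H]3C(=O)C=C(C)[C@H]2[C@@H]3C1(C)C
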